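## Retrosynthetic overview

1. The target comes from global desilylation of its bis-silyl ether; the ten-membered carbocycle (ring B) is closed last by ring-closing metathesis at C1=C10.
2. The C8 ester C–O bond is made with inversion (Mitsunobu) on a 7,8-anti alcohol, installing the 3-methylbutanoate directly.
3. The C7–C8 bond comes from a zinc Barbier reaction between a (5R)-3-(bromomethyl)butenolide and a β,γ-unsaturated aldehyde.
4. Key step: the lactone (ring A, formed first), its C6–O bond and the C6 stereocentre arise together in a catalytic enantioselective 1,4-bromolactonisation of an achiral trienoic acid.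
5. The trienoic acid comes from a Horner–Wadsworth–Emmons reaction on an enal whose C4=C5 geometry is fixed by a crossed aldol condensation of hex-5-enal with glyoxal mono-acetal.

Assumption: atoms are referred to by germacrane numbering (C6 = lactone carbinol carbon, C7 = ring-fusion carbon, C8 = ester-bearing carbon, C1=C10 and C4=C5 = ring alkenes, C14/C15 = hydroxymethyl carbons on C10/C4). Hex-5-enal, 60% aqueous 2,2-dimethoxyacetaldehyde, ethyl 2-(bromomethyl)prop-2-enoate, triethyl phosphite, 2-methylprop-2-en-1-ol, paraformaldehyde and 3-methylbutanoic acid are taken as catalogue chemicals.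

## Route

Step 1
Reactants: 1 hex-5-enal; 2 2,2-dimethoxyacetaldehyde
Product: 4 (2E)-2-(but-3-en-1-yl)-4,4-dimethoxybut-2-enal, via aldol adduct 3 (not isolated)
Conditions: 2 (60% aq., 1.5 equiv), pyrrolidine (20 mol%), EtCO2H (20 mol%), toluene, 60 °C, slow addition of 1
Reagents that add atoms: none
Why: Amine-catalysed crossed aldol condensation (enamine of 1 adds to the non-enolisable aldehyde 2, then dehydration), giving under thermodynamic control the 2-alkyl-2-enal with formyl trans to the acetal carbon, which fixes the C4=C5 geometry (butenyl chain cis to the future C6).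

Step 2
Reactants: 4 (2E)-2-(but-3-en-1-yl)-4,4-dimethoxybut-2-enal
Product: 5 (2E)-2-(but-3-en-1-yl)-4,4-dimethoxybut-2-en-1-ol
Conditions: NaBH4, CeCl3·7H2O, MeOH, 0 °C
Reagents that add atoms: none
Why: Luche 1,2-reduction of the enal to the allylic alcohol (C15) without touching the acetal or the alkenes.

Step 3
Reactants: 5 (2E)-2-(but-3-en-1-yl)-4,4-dimethoxybut-2-en-1-ol
Product: 6 {[(2E)-2-(but-3-en-1-yl)-4,4-dimethoxybut-2-en-1-yl]oxy}(tert-butyl)dimethylsilane
Conditions: TBSCl, imidazole, CH2Cl2, 0 °C to rt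
Reagents that add atoms: tert-butyldimethylsilyl chloride, CC(C)(C)[Si](C)(C)Cl
Why: Standard silylation of the primary allylic alcohol, which must stay masked through the later esterification at C8.

Step 4
Reactants: 6 {[(2E)-2-(but-3-en-1-yl)-4,4-dimethoxybut-2-en-1-yl]oxy}(tert-butyl)dimethylsilane
Product: 7 (2E)-3-({[tert-butyl(dimethyl)silyl]oxy}methyl)hepta-2,6-dienal
Conditions: Amberlyst-15, acetone/H2O 20:1, 0 °C to rt
Reagents that add atoms: water, O
Why: Mild acid hydrolysis of the allylic dimethyl acetal, which is far more labile than the primary silyl ether, releases the C6 aldehyde with the alkene geometry retained.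

Step 5
Reactants: 8 ethyl 2-(bromomethyl)prop-2-enoate; 9 triethyl phosphite
Product: 10 ethyl 2-[(diethoxyphosphoryl)methyl]prop-2-enoate
Conditions: neat, 90 °C, distil off EtBr
Reagents that add atoms: none
Why: Michaelis–Arbuzov reaction of the allylic bromide with the phosphite (direct and allylic-transposed attack give the same product).

Step 6
Reactants: 7 (2E)-3-({[tert-butyl(dimethyl)silyl]oxy}methyl)hepta-2,6-dienal; 10 ethyl 2-[(diethoxyphosphoryl)methyl]prop-2-enoate
Product: 11 ethyl (3E,5E)-6-({[tert-butyl(dimethyl)silyl]oxy}methyl)-2-methylidenedeca-3,5,9-trienoate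
Conditions: LiN(SiMe3)2, THF, −78 °C, then 7, −78 to 0 °C
Reagents that add atoms: none
Why: Horner–Wadsworth–Emmons olefination through the phosphorus-bearing carbon of the allylic phosphonate anion gives the E-configured 2-carbethoxy-1,3-diene (C6=C7) and leaves C4=C5 unchanged.

Step 7
Reactants: 11 ethyl (3E,5E)-6-({[tert-butyl(dimethyl)silyl]oxy}methyl)-2-methylidenedeca-3,5,9-trienoate
Product: 12 (3E,5E)-6-({[tert-butyl(dimethyl)silyl]oxy}methyl)-2-methylidenedeca-3,5,9-trienoic acid
Conditions: LiOH, THF/H2O 3:1, 0 °C to rt; then 0.5 M HCl to pH 4, 0 °C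
Reagents that add atoms: lithium hydroxide, [Li+].[OH-]
Why: Ester saponification under conditions that spare the silyl ether; the acid is kept cold and dilute and used at once.

Step 8
Reactants: 12 (3E,5E)-6-({[tert-butyl(dimethyl)silyl]oxy}methyl)-2-methylidenedeca-3,5,9-trienoic acid
Product: 13 (5R)-3-(bromomethyl)-5-[(1E)-2-({[tert-butyl(dimethyl)silyl]oxy}methyl)hexa-1,5-dien-1-yl]furan-2(5H)-one
Conditions: NBS (1.1 equiv), quinine- or quinidine-derived 9-epi-amino 3,5-bis(trifluoromethyl)phenyl urea catalyst (10 mol%, the pseudo-enantiomer that leads to the 5R butenolide), CHCl3/toluene 1:1, −60 °C, dark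
Reagents that add atoms: N-bromosuccinimide, O=C1CCC(=O)N1Br
Why: Proposed new method: catalytic enantioselective 1,4-bromolactonisation of a cross-conjugated 2-methylene-3,5-dienoic acid, in which the catalyst quinuclidine holds the carboxylate as an ion pair while the urea activates NBS, bromine is delivered to the terminal CH2 of the s-trans 2-carboxy-diene and the carboxylate oxygen closes onto C6 (five-membered ring, new C7=C11 bond), so that the C6–O bond, ring A, the C6 stereocentre (face chosen by the catalyst) and the allylic bromide needed in step 12 arise in one operation; the closest known reactions are cinchona-urea-catalysed 1,4-bromolactonisation of conjugated enynes and 5-endo halolactonisation of β,γ-unsaturated acids.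

Step 9
Reactants: 14 2-methylprop-2-en-1-ol
Product: 15 tert-butyldimethyl[(2-methylprop-2-en-1-yl)oxy]silane
Conditions: TBSCl, imidazole, CH2Cl2, 0 °C to rt
Reagents that add atoms: tert-butyldimethylsilyl chloride, CC(C)(C)[Si](C)(C)Cl
Why: Standard silylation of the primary allylic alcohol (future C14 oxygen).

Step 10
Reactants: 15 tert-butyldimethyl[(2-methylprop-2-en-1-yl)oxy]silane; 16 formaldehyde (as paraformaldehyde)
Product: 17 3-({[tert-butyl(dimethyl)silyl]oxy}methyl)but-3-en-1-ol
Conditions: (CH2O)n, Me2AlCl (2 equiv), CH2Cl2, −78 to 0 °C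
Reagents that add atoms: none
Why: Me2AlCl-promoted carbonyl-ene reaction of the 1,1-disubstituted alkene with formaldehyde, with hydrogen transfer from the methyl group, gives the homoallylic alcohol (C8) and keeps the 1,1-disubstituted alkene.

Step 11
Reactants: 17 3-({[tert-butyl(dimethyl)silyl]oxy}methyl)but-3-en-1-ol
Product: 18 3-({[tert-butyl(dimethyl)silyl]oxy}methyl)but-3-enal
Conditions: Dess–Martin periodinane, CH2Cl2, 0 °C; short silica plug, used at once
Reagents that add atoms: none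
Why: Neutral Dess–Martin oxidation gives the β,γ-unsaturated aldehyde without isomerisation into conjugation.

Step 12
Reactants: 13 (5R)-3-(bromomethyl)-5-[(1E)-2-({[tert-butyl(dimethyl)silyl]oxy}methyl)hexa-1,5-dien-1-yl]furan-2(5H)-one; 18 3-({[tert-butyl(dimethyl)silyl]oxy}methyl)but-3-enal
Product: 20 (4R,5R)-4-[(1S)-3-({[tert-butyl(dimethyl)silyl]oxy}methyl)-1-hydroxybut-3-en-1-yl]-5-[(1E)-2-({[tert-butyl(dimethyl)silyl]oxy}methyl)hexa-1,5-dien-1-yl]-3-methylideneoxolan-2-one, via allylzinc bromide 19 (not isolated)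
Conditions: Zn dust (3 equiv), THF/sat. aq. NH4Cl 2:1, 0 °C to rt
Reagents that add atoms: none
Why: Zinc Barbier allylation in which the allylzinc adds through its ring carbon (C7) via a closed chair transition state, the aldehyde approaching the butenolide face anti to the C6 alkenyl group (sets C7, trans-lactone) with its chain equatorial on the geometrically fixed allyl unit (sets C8 as the 7,8-anti, 1S carbinol, the epimer of what the target needs).

Step 13
Reactants: 20 (4R,5R)-4-[(1S)-3-({[tert-butyl(dimethyl)silyl]oxy}methyl)-1-hydroxybut-3-en-1-yl]-5-[(1E)-2-({[tert-butyl(dimethyl)silyl]oxy}methyl)hexa-1,5-dien-1-yl]-3-methylideneoxolan-2-one; 21 3-methylbutanoic acid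
Product: 22 (1R)-3-({[tert-butyl(dimethyl)silyl]oxy}methyl)-1-{(2R,3R)-2-[(1E)-2-({[tert-butyl(dimethyl)silyl]oxy}methyl)hexa-1,5-dien-1-yl]-4-methylidene-5-oxooxolan-3-yl}but-3-en-1-yl 3-methylbutanoate
Conditions: 21 (3 equiv), PPh3 (3 equiv), DIAD (3 equiv), toluene, 0 °C to rt
Reagents that add atoms: none
Why: Mitsunobu esterification, in which SN2 displacement of the alkoxyphosphonium by the carboxylate forms the C8–O ester bond with inversion, giving the required 8R configuration and the 3-methylbutanoate in one step.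

Step 14
Reactants: 22 (1R)-3-({[tert-butyl(dimethyl)silyl]oxy}methyl)-1-{(2R,3R)-2-[(1E)-2-({[tert-butyl(dimethyl)silyl]oxy}methyl)hexa-1,5-dien-1-yl]-4-methylidene-5-oxooxolan-3-yl}but-3-en-1-yl 3-methylbutanoate
Product: 23 (3aR,4R,6E,10E,11aR)-6,10-bis({[tert-butyl(dimethyl)silyl]oxy}methyl)-3-methylidene-2-oxo-2,3,3a,4,5,8,9,11a-octahydrocyclodeca[b]furan-4-yl 3-methylbutanoate
Conditions: RuCl2(H2IMes)(=CH-C6H4-2-OiPr) (second-generation Hoveyda–Grubbs catalyst, 15 mol% in portions), toluene (0.5 mM), 90 °C, argon sparge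
Reagents that add atoms: none
Why: Ring-closing olefin metathesis in which the only monosubstituted alkene (C1) loads the ruthenium carbene and can close productively only onto the 1,1-disubstituted C10 alkene, the ten-membered ring forming the new trisubstituted alkene ring-cis (C2 cis to C9, CIP E) as the target requires.

Step 15
Reactants: 23 (3aR,4R,6E,10E,11aR)-6,10-bis({[tert-butyl(dimethyl)silyl]oxy}methyl)-3-methylidene-2-oxo-2,3,3a,4,5,8,9,11a-octahydrocyclodeca[b]furan-4-yl 3-methylbutanoate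
Product: 24 (3aR,4R,6E,10E,11aR)-6,10-bis(hydroxymethyl)-3-methylidene-2-oxo-2,3,3a,4,5,8,9,11a-octahydrocyclodeca[b]furan-4-yl 3-methylbutanoate
Conditions: HF·pyridine, pyridine, THF, 0 °C to rt
Reagents that add atoms: none
Why: Fluoride-driven Si–O cleavage under buffered, mildly acidic conditions that leave the ester, the α-methylene lactone and both allylic alcohols intact; no stereocentre is touched.

## Compound list

1 | hex-5-enal | C=CCCCC=O | starting material
2 | 2,2-dimethoxyacetaldehyde | COC(OC)C=O | starting material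
3 | 2-(but-3-en-1-yl)-3-hydroxy-4,4-dimethoxybutanal (aldol adduct, diastereomer mixture) | O=CC(CCC=C)C(O)C(OC)OC | intermediate (not isolated)
4 | (2E)-2-(but-3-en-1-yl)-4,4-dimethoxybut-2-enal | O=C/C(CCC=C)=C/C(OC)OC | intermediate
5 | (2E)-2-(but-3-en-1-yl)-4,4-dimethoxybut-2-en-1-ol | OC/C(CCC=C)=C/C(OC)OC | intermediate
6 | {[(2E)-2-(but-3-en-1-yl)-4,4-dimethoxybut-2-en-1-yl]oxy}(tert-butyl)dimethylsilane | CC(C)(C)[Si](C)(C)OC/C(CCC=C)=C/C(OC)OC | intermediate
7 | (2E)-3-({[tert-butyl(dimethyl)silyl]oxy}methyl)hepta-2,6-dienal | O=C/C=C(/CO[Si](C)(C)C(C)(C)C)CCC=C | intermediate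
8 | ethyl 2-(bromomethyl)prop-2-enoate | C=C(CBr)C(=O)OCC | starting material
9 | triethyl phosphite | CCOP(OCC)OCC | starting material
10 | ethyl 2-[(diethoxyphosphoryl)methyl]prop-2-enoate | C=C(CP(=O)(OCC)OCC)C(=O)OCC | intermediate
11 | ethyl (3E,5E)-6-({[tert-butyl(dimethyl)silyl]oxy}methyl)-2-methylidenedeca-3,5,9-trienoate | C=C(C(=O)OCC)/C=C/C=C(/CO[Si](C)(C)C(C)(C)C)CCC=C | intermediate
12 | (3E,5E)-6-({[tert-butyl(dimethyl)silyl]oxy}methyl)-2-methylidenedeca-3,5,9-trienoic acid | C=C(C(=O)O)/C=C/C=C(/CO[Si](C)(C)C(C)(C)C)CCC=C | intermediate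
13 | (5R)-3-(bromomethyl)-5-[(1E)-2-({[tert-butyl(dimethyl)silyl]oxy}methyl)hexa-1,5-dien-1-yl]furan-2(5H)-one | O=C1O[C@H](/C=C(/CO[Si](C)(C)C(C)(C)C)CCC=C)C=C1CBr | intermediate
14 | 2-methylprop-2-en-1-ol | C=C(C)CO | starting material
15 | tert-butyldimethyl[(2-methylprop-2-en-1-yl)oxy]silane | C=C(C)CO[Si](C)(C)C(C)(C)C | intermediate
16 | formaldehyde (as paraformaldehyde) | C=O | starting material
17 | 3-({[tert-butyl(dimethyl)silyl]oxy}methyl)but-3-en-1-ol | OCCC(=C)CO[Si](C)(C)C(C)(C)C | intermediate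
18 | 3-({[tert-butyl(dimethyl)silyl]oxy}methyl)but-3-enal | O=CCC(=C)CO[Si](C)(C)C(C)(C)C | intermediate
19 | bromo({(5R)-5-[(1E)-2-({[tert-butyl(dimethyl)silyl]oxy}methyl)hexa-1,5-dien-1-yl]-2-oxo-2,5-dihydrofuran-3-yl}methyl)zinc (allylzinc bromide) | O=C1O[C@H](/C=C(/CO[Si](C)(C)C(C)(C)C)CCC=C)C=C1C[Zn]Br | intermediate (not isolated)
20 | (4R,5R)-4-[(1S)-3-({[tert-butyl(dimethyl)silyl]oxy}methyl)-1-hydroxybut-3-en-1-yl]-5-[(1E)-2-({[tert-butyl(dimethyl)silyl]oxy}methyl)hexa-1,5-dien-1-yl]-3-methylideneoxolan-2-one | C=C1C(=O)O[C@H](/C=C(/CO[Si](C)(C)C(C)(C)C)CCC=C)[C@H]1[C@@H](O)CC(=C)CO[Si](C)(C)C(C)(C)C | intermediate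
21 | 3-methylbutanoic acid | CC(C)CC(=O)O | starting material
22 | (1R)-3-({[tert-butyl(dimethyl)silyl]oxy}methyl)-1-{(2R,3R)-2-[(1E)-2-({[tert-butyl(dimethyl)silyl]oxy}methyl)hexa-1,5-dien-1-yl]-4-methylidene-5-oxooxolan-3-yl}but-3-en-1-yl 3-methylbutanoate | C=C1C(=O)O[C@H](/C=C(/CO[Si](C)(C)C(C)(C)C)CCC=C)[C@H]1[C@H](OC(=O)CC(C)C)CC(=C)CO[Si](C)(C)C(C)(C)C | intermediate
23 | (3aR,4R,6E,10E,11aR)-6,10-bis({[tert-butyl(dimethyl)silyl]oxy}methyl)-3-methylidene-2-oxo-2,3,3a,4,5,8,9,11a-octahydrocyclodeca[b]furan-4-yl 3-methylbutanoate | C=C1C(=O)O[C@@H]2/C=C(/CO[Si](C)(C)C(C)(C)C)CC/C=C(/CO[Si](C)(C)C(C)(C)C)C[C@@H](OC(=O)CC(C)C)[C@@H]12 | intermediate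
24 | (3aR,4R,6E,10E,11aR)-6,10-bis(hydroxymethyl)-3-methylidene-2-oxo-2,3,3a,4,5,8,9,11a-octahydrocyclodeca[b]furan-4-yl 3-methylbutanoate | C=C1C(=O)O[C@@H]2/C=C(/CO)CC/C=C(/CO)C[C@@H](OC(=O)CC(C)C)[C@@H]12 | target

## Step count and risks

Total steps: 15. Longest linear sequence: 11 (steps 1, 2, 3, 4, 6, 7, 8, 12, 13, 14, 15).

**Step 8 (proposed new bromolactonisation).** The risks are bromine delivery to the remote trisubstituted alkene, 1,2- instead of 1,4-addition, and insufficient enantioselectivity. A 1,2-adduct would be the allylic isomer of 13 and would give the same allylzinc 19. Fallback with known chemistry, setting out from 7 and coming back at 13: zinc alkynylation of 7 with triethyl(prop-2-yn-1-yloxy)silane (Me2Zn, the ProPhenol ligand enantiomer that gives the 4R carbinol, toluene, 0 °C) gives (4R,5E)-6-({[tert-butyl(dimethyl)silyl]oxy}methyl)-1-(triethylsilyloxy)deca-5,9-dien-2-yn-4-ol F1. Hydroxyl-directed trans-hydroalumination with NaAlH2(OCH2CH2OMe)2 followed by an iodine quench gives (2Z,4R,5E)-6-({[tert-butyl(dimethyl)silyl]oxy}methyl)-2-iodo-1-(triethylsilyloxy)deca-2,5,9-trien-4-ol F2. Carbonylative lactonisation (PdCl2(PPh3)2, CO 1 atm, K2CO3, THF) gives (5R)-5-[(1E)-2-({[tert-butyl(dimethyl)silyl]oxy}methyl)hexa-1,5-dien-1-yl]-3-[(triethylsilyloxy)methyl]furan-2(5H)-one F3. Selective removal of the triethylsilyl group (PPTS, MeOH, 0 °C) gives (5R)-5-[(1E)-2-({[tert-butyl(dimethyl)silyl]oxy}methyl)hexa-1,5-dien-1-yl]-3-(hydroxymethyl)furan-2(5H)-one F4, and CBr4/PPh3 converts F4 into 13.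

**Step 13 (Mitsunobu inversion at C8).** The alcohol is hindered, the acid is only moderately acidic, elimination towards the C7=C8 diene is possible, and PPh3 can add to the α-methylene lactone. The C8 configuration of 20 is predicted from the chair transition state and should be confirmed before this step. Fallback, setting out from 13 (with 18 and 21) and coming back at 22: stannylation of 13 with (Bu3Sn)2 and Pd(PPh3)4 in THF gives (5R)-5-[(1E)-2-({[tert-butyl(dimethyl)silyl]oxy}methyl)hexa-1,5-dien-1-yl]-3-[(tributylstannyl)methyl]furan-2(5H)-one F5. BF3·OEt2-promoted addition of F5 to aldehyde 18 (CH2Cl2, −78 °C) goes through an open transition state, which is syn-selective for γ-substituted allylstannanes, and gives (4R,5R)-4-[(1R)-3-({[tert-butyl(dimethyl)silyl]oxy}methyl)-1-hydroxybut-3-en-1-yl]-5-[(1E)-2-({[tert-butyl(dimethyl)silyl]oxy}methyl)hexa-1,5-dien-1-yl]-3-methylideneoxolan-2-one F6. F6 already has the 8R configuration and is esterified with retention by acid 21 (DCC, DMAP) to give 22.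

**Step 14 (ring-closing metathesis to a strained ten-membered ring with a trisubstituted alkene).** The risks are oligomerisation and slow closure onto the hindered 1,1-disubstituted alkene flanked by a silyl ether. Fallback, setting out from 22 and coming back at 24: desilylation first (HF·pyridine, THF) gives (1R)-3-(hydroxymethyl)-1-{(2R,3R)-2-[(1E)-2-(hydroxymethyl)hexa-1,5-dien-1-yl]-4-methylidene-5-oxooxolan-3-yl}but-3-en-1-yl 3-methylbutanoate F7. Ring-closing metathesis of F7 with the same ruthenium catalyst, now helped by the free allylic hydroxyl on the 1,1-disubstituted alkene and by the absence of silyl bulk, gives the target 24 directly.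

## Further compounds

F1 | step 8 | (4R,5E)-6-({[tert-butyl(dimethyl)silyl]oxy}methyl)-1-(triethylsilyloxy)deca-5,9-dien-2-yn-4-ol | CC[Si](CC)(CC)OCC#C[C@H](O)/C=C(/CO[Si](C)(C)C(C)(C)C)CCC=C
F2 | step 8 | (2Z,4R,5E)-6-({[tert-butyl(dimethyl)silyl]oxy}methyl)-2-iodo-1-(triethylsilyloxy)deca-2,5,9-trien-4-ol | CC[Si](CC)(CC)OC/C(I)=C/[C@H](O)/C=C(/CO[Si](C)(C)C(C)(C)C)CCC=C
F3 | step 8 | (5R)-5-[(1E)-2-({[tert-butyl(dimethyl)silyl]oxy}methyl)hexa-1,5-dien-1-yl]-3-[(triethylsilyloxy)methyl]furan-2(5H)-one | O=C1O[C@H](/C=C(/CO[Si](C)(C)C(C)(C)C)CCC=C)C=C1CO[Si](CC)(CC)CC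
F4 | step 8 | (5R)-5-[(1E)-2-({[tert-butyl(dimethyl)silyl]oxy}methyl)hexa-1,5-dien-1-yl]-3-(hydroxymethyl)furan-2(5H)-one | O=C1O[C@H](/C=C(/CO[Si](C)(C)C(C)(C)C)CCC=C)C=C1CO
F5 | step 13 | (5R)-5-[(1E)-2-({[tert-butyl(dimethyl)silyl]oxy}methyl)hexa-1,5-dien-1-yl]-3-[(tributylstannyl)methyl]furan-2(5H)-one | O=C1O[C@H](/C=C(/CO[Si](C)(C)C(C)(C)C)CCC=C)C=C1C[Sn](CCCC)(CCCC)CCCC
F6 | step 13 | (4R,5R)-4-[(1R)-3-({[tert-butyl(dimethyl)silyl]oxy}methyl)-1-hydroxybut-3-en-1-yl]-5-[(1E)-2-({[tert-butyl(dimethyl)silyl]oxy}methyl)hexa-1,5-dien-1-yl]-3-methylideneoxolan-2-one | C=C1C(=O)O[C@H](/C=C(/CO[Si](C)(C)C(C)(C)C)CCC=C)[C@H]1[C@H](O)CC(=C)CO[Si](C)(C)C(C)(C)C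
F7 | step 14 | (1R)-3-(hydroxymethyl)-1-{(2R,3R)-2-[(1E)-2-(hydroxymethyl)hexa-1,5-dien-1-yl]-4-methylidene-5-oxooxolan-3-yl}but-3-en-1-yl 3-methylbutanoate | C=C1C(=O)O[C@H](/C=C(/CO)CCC=C)[C@H]1[C@H](OC(=O)CC(C)C)CC(=C)CO
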